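**Retrosynthetic overview**

- Target 12 ⇒ C9–O aryl ether (Mitsunobu reaction with eugenol) + phenylcoumaran alcohol 10. The silyl ether on ring C and the acyl sultam at C9 are the only temporary groups.
- Core ⇒ eugenol + N-feruloyl camphorsultam 5. O1–C2 and C3–C3a are made together in one oxidative cross-coupling, a [3+2] annulation of the O–C(ortho) unit of a phenol onto the C7=C8 bond of the cinnamoyl unit. C9 stays at the carboxyl level so that the auxiliary sits next to C3, and is reduced afterwards.
- Enabling feature: the free 4-OH of ring C (the aryl group on C2) lies para to C2. C2 can therefore be the methide carbon of a p-quinone methide, and C3 the β-carbon spin site of the same phenoxyl radical. Ring A is a guaiacol whose O1 and only free ortho carbon (C3a) are the two atoms that close ring B.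
- Ring order: rings A, C and D are bought (eugenol twice, ferulic acid). Ring B (the dihydrofuran) is the only ring formed, in the key step, together with both stereocenters (C3 by the sultam, C2 trans to C3).

Key step: step 3

Assumption: the sense of induction is taken from the usual model for uncatalysed additions to N-enoyl camphorsultams (anti, s-cis conformer, approach to the α-carbon face remote from the pseudo-axial sulfonyl oxygen), which points to the (2S)-sultam; if the other face is preferred, the equally available (2R)-sultam is used with no other change.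

**Route**

Step 1
Reactants: 1 (E)-3-(4-acetoxy-3-methoxyphenyl)prop-2-enoic acid (O-acetylferulic acid); 2 (1R,2S,4S)-bornane-10,2-sultam ((+)-2,10-camphorsultam)
Product: 4 N-[(E)-3-(4-acetoxy-3-methoxyphenyl)prop-2-enoyl]-(2S)-bornane-10,2-sultam, via acid chloride 3 (not isolated)
Conditions: (COCl)2, cat. DMF, CH2Cl2, 0 °C to rt, evaporate; then 2, Et3N, cat. DMAP, CH2Cl2, 0 °C to rt
Reagents that add atoms: none
Why: Acid chloride formation followed by DMAP-catalysed N-acylation of the sulfonamide N–H is routine for this sultam, the aryl acetate masks the phenol during activation, and no stereocenter is formed.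

Step 2
Reactants: 4 N-[(E)-3-(4-acetoxy-3-methoxyphenyl)prop-2-enoyl]-(2S)-bornane-10,2-sultam
Product: 5 N-[(E)-3-(4-hydroxy-3-methoxyphenyl)prop-2-enoyl]-(2S)-bornane-10,2-sultam (N-feruloyl sultam)
Conditions: pyrrolidine (1.2 equiv), CH2Cl2, 0 °C
Reagents that add atoms: none
Why: Aminolysis of an aryl acetate (an activated ester) by a secondary amine should be far faster than attack at the hindered, conjugated N-acyl sultam, so the phenol needed for the oxidation is freed selectively and no stereocenter is involved.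

Step 3
Reactants: 5 N-feruloyl-(2S)-bornane-10,2-sultam; 6 eugenol (4-allyl-2-methoxyphenol)
Product: 8 N-{[(2S,3S)-5-allyl-2-(4-hydroxy-3-methoxyphenyl)-7-methoxy-2,3-dihydro-1-benzofuran-3-yl]carbonyl}-(2S)-bornane-10,2-sultam, via quinone methide 7 (not isolated)
Conditions: Ag2O (2.5 equiv, in portions), 6 (4 equiv), CH2Cl2/acetone 2:1, rt, dark
Reagents that add atoms: none
Why: Oxidative phenol cross-coupling: Ag2O removes one electron and one proton from each phenol, the two phenoxyl radicals join the β-carbon (C8) of 5 to the free ortho carbon (C6) of 6 to form C3–C3a, ring A rearomatises to quinone methide 7, and the ring A hydroxyl then adds to the methide carbon to form O1–C2. The closest known reaction is the oxidative dimerisation of ferulic acid derivatives to phenylcoumarans with Ag2O or a peroxidase, including its auxiliary-controlled form with ferulic amides of camphorsultam; here it is run as a cross-coupling. Ring B closes by 5-exo-trig conjugate (1,6-) addition of a phenol to the p-quinone methide. C3 is set in the C–C coupling by the sultam, whose anti, s-cis N-enoyl conformer should expose the Si face of C8, and C2 is set by C3, the aryl group closing trans to the acyl group in what is also the more stable arrangement. The step needs cross- over homo-coupling and C–C over C–O coupling: the fourfold excess of 6 should make the eugenyl radical the usual partner of the radical of 5, the allyl and methoxy groups of 6 leave C6 as its only unsubstituted ring carbon bearing spin density, and coupling of the β-carbon to a guaiacol ortho carbon is the expected main mode for feruloyl radicals. The minor (2R,3R) diastereomer, dehydrodieugenol and the homodimer of 5 should differ enough from 8 to be removed by chromatography and crystallisation.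

Step 4
Reactants: 8 N-{[(2S,3S)-5-allyl-2-(4-hydroxy-3-methoxyphenyl)-7-methoxy-2,3-dihydro-1-benzofuran-3-yl]carbonyl}-(2S)-bornane-10,2-sultam
Product: 9 N-{[(2S,3S)-5-allyl-2-(4-{[tert-butyl(dimethyl)silyl]oxy}-3-methoxyphenyl)-7-methoxy-2,3-dihydro-1-benzofuran-3-yl]carbonyl}-(2S)-bornane-10,2-sultam
Conditions: TBSCl, imidazole, DMF, rt
Reagents that add atoms: tert-butyldimethylsilyl chloride (TBSCl), CC(C)(C)[Si](C)(C)Cl
Why: Imidazole-promoted silyl ether formation at the ring C phenol removes the only acidic OH before the hydride and Mitsunobu steps, under conditions too mild to enolise C3.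

Step 5
Reactants: 9 silyl ether of the coupled acyl sultam
Product: 10 [(2S,3R)-5-allyl-2-(4-{[tert-butyl(dimethyl)silyl]oxy}-3-methoxyphenyl)-7-methoxy-2,3-dihydro-1-benzofuran-3-yl]methanol
Conditions: LiBH4, THF/MeOH, 0 °C to rt
Reagents that add atoms: none
Why: Reductive cleavage of the N-acyl sultam by hydride (activated amide to primary alcohol) releases the auxiliary for recovery and brings C9 to the alcohol level without touching the terminal alkenes, the silyl ether or the stereocenters, after which C3 is no longer enolisable.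

Step 6
Reactants: 10 [(2S,3R)-5-allyl-2-(4-{[tert-butyl(dimethyl)silyl]oxy}-3-methoxyphenyl)-7-methoxy-2,3-dihydro-1-benzofuran-3-yl]methanol; 6 eugenol
Product: 11 tert-butyl{4-[(2S,3R)-5-allyl-3-[(4-allyl-2-methoxyphenoxy)methyl]-7-methoxy-2,3-dihydro-1-benzofuran-2-yl]-2-methoxyphenoxy}dimethylsilane
Conditions: 6 (1.5 equiv), PPh3, DIAD, THF, 0 °C to rt
Reagents that add atoms: none
Why: The Mitsunobu reaction of a primary alcohol with a phenol forms the C9–O aryl ether at a carbon that is not stereogenic, so neither stereocenter is affected.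

Step 7
Reactants: 11 silyl-protected target
Product: 12 4-[(2S,3R)-5-allyl-3-[(4-allyl-2-methoxyphenoxy)methyl]-7-methoxy-2,3-dihydro-1-benzofuran-2-yl]-2-methoxyphenol (target)
Conditions: Bu4NF, AcOH, THF, 0 °C
Reagents that add atoms: none
Why: Fluoride cleavage of the aryl silyl ether, buffered with AcOH so that no free phenoxide para to C2 can open ring B, frees the ring C phenol and should give the target with both stereocenters untouched.

**Compound list**

1 | (E)-3-(4-acetoxy-3-methoxyphenyl)prop-2-enoic acid | CC(=O)Oc1ccc(/C=C/C(=O)O)cc1OC | starting material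
2 | (1R,2S,4S)-bornane-10,2-sultam, (+)-2,10-camphorsultam | CC1(C)[C@H]2CC[C@@]13CS(=O)(=O)N[C@H]3C2 | starting material
3 | (E)-3-(4-acetoxy-3-methoxyphenyl)prop-2-enoyl chloride | CC(=O)Oc1ccc(/C=C/C(=O)Cl)cc1OC | intermediate
4 | N-[(E)-3-(4-acetoxy-3-methoxyphenyl)prop-2-enoyl]-(2S)-bornane-10,2-sultam | CC1(C)[C@H]2CC[C@@]13CS(=O)(=O)N(C(=O)/C=C/c4ccc(OC(C)=O)c(OC)c4)[C@H]3C2 | intermediate
5 | N-[(E)-3-(4-hydroxy-3-methoxyphenyl)prop-2-enoyl]-(2S)-bornane-10,2-sultam | CC1(C)[C@H]2CC[C@@]13CS(=O)(=O)N(C(=O)/C=C/c4ccc(O)c(OC)c4)[C@H]3C2 | intermediate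
6 | eugenol (4-allyl-2-methoxyphenol) | C=CCc1ccc(O)c(OC)c1 | starting material
7 | N-[(2R)-2-(5-allyl-2-hydroxy-3-methoxyphenyl)-3-(3-methoxy-4-oxocyclohexa-2,5-dien-1-ylidene)propanoyl]-(2S)-bornane-10,2-sultam (p-quinone methide, methide geometry not defined) | CC1(C)[C@H]2CC[C@@]13CS(=O)(=O)N(C(=O)[C@H](C=C4C=CC(=O)C(OC)=C4)c5cc(CC=C)cc(OC)c5O)[C@H]3C2 | intermediate
8 | N-{[(2S,3S)-5-allyl-2-(4-hydroxy-3-methoxyphenyl)-7-methoxy-2,3-dihydro-1-benzofuran-3-yl]carbonyl}-(2S)-bornane-10,2-sultam | CC1(C)[C@H]2CC[C@@]13CS(=O)(=O)N(C(=O)[C@H]4c5cc(CC=C)cc(OC)c5O[C@@H]4c6ccc(O)c(OC)c6)[C@H]3C2 | intermediate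
9 | N-{[(2S,3S)-5-allyl-2-(4-{[tert-butyl(dimethyl)silyl]oxy}-3-methoxyphenyl)-7-methoxy-2,3-dihydro-1-benzofuran-3-yl]carbonyl}-(2S)-bornane-10,2-sultam | CC1(C)[C@H]2CC[C@@]13CS(=O)(=O)N(C(=O)[C@H]4c5cc(CC=C)cc(OC)c5O[C@@H]4c6ccc(O[Si](C)(C)C(C)(C)C)c(OC)c6)[C@H]3C2 | intermediate
10 | [(2S,3R)-5-allyl-2-(4-{[tert-butyl(dimethyl)silyl]oxy}-3-methoxyphenyl)-7-methoxy-2,3-dihydro-1-benzofuran-3-yl]methanol | OC[C@H]1c2cc(CC=C)cc(OC)c2O[C@@H]1c3ccc(O[Si](C)(C)C(C)(C)C)c(OC)c3 | intermediate
11 | tert-butyl{4-[(2S,3R)-5-allyl-3-[(4-allyl-2-methoxyphenoxy)methyl]-7-methoxy-2,3-dihydro-1-benzofuran-2-yl]-2-methoxyphenoxy}dimethylsilane | C=CCc1ccc(OC[C@H]2c3cc(CC=C)cc(OC)c3O[C@@H]2c4ccc(O[Si](C)(C)C(C)(C)C)c(OC)c4)c(OC)c1 | intermediate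
12 | 4-[(2S,3R)-5-allyl-3-[(4-allyl-2-methoxyphenoxy)methyl]-7-methoxy-2,3-dihydro-1-benzofuran-2-yl]-2-methoxyphenol | C=CCc1ccc(OC[C@H]2c3cc(CC=C)cc(OC)c3O[C@@H]2c2ccc(O)c(OC)c2)c(OC)c1 | target

**Step count and risks**

Total steps: 7. Longest linear sequence: 7 steps (1 to 12).

Steps most likely to fail:

1. Step 3. Homo-coupling of either phenol may outrun cross-coupling, C–O coupling may compete with C–C coupling, and the facial selectivity at C8 may be low. The fallback sets out from eugenol 6 and returns at 11. It adds the eugenol phenoxyl radical to a non-phenolic styrene that already carries ring D, so only one phenol can be oxidised and no auxiliary is needed. Commercial ethyl ferulate is silylated (TBSCl, imidazole) to ethyl (E)-3-(4-{[tert-butyl(dimethyl)silyl]oxy}-3-methoxyphenyl)prop-2-enoate F1. Reduction with i-Bu2AlH gives (E)-3-(4-{[tert-butyl(dimethyl)silyl]oxy}-3-methoxyphenyl)prop-2-en-1-ol F2. Mitsunobu etherification with 6 gives the (E)-cinnamyl eugenyl ether F3. Oxidative [3+2] coupling of 6 with F3 (cat. FeCl3, DDQ, the known coupling of phenols with anethole-type alkenes) should give the racemic trans-dihydrobenzofuran F4. Preparative HPLC on a chiral stationary phase then gives 11, and step 7 follows.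

2. Step 5. Hydride attack at the hindered, α-branched acyl sultam may be slow, so that alkoxide-induced enolisation at C3 and opening of ring B compete. The fallback sets out from 9 and returns at 10. The auxiliary is first exchanged by transesterification (Ti(OEt)4, EtOH, reflux) to ethyl (2S,3S)-5-allyl-2-(4-{[tert-butyl(dimethyl)silyl]oxy}-3-methoxyphenyl)-7-methoxy-2,3-dihydro-1-benzofuran-3-carboxylate F5. This unhindered ester is reduced with i-Bu2AlH (CH2Cl2, −78 °C) to 10.

3. Step 6. Dehydration toward the 3-methylene compound, or slow substitution at the β-branched primary carbon, may replace ether formation. The fallback sets out from 10 and returns at 11. An Appel reaction (I2, PPh3, imidazole) gives tert-butyl{4-[(2S,3S)-5-allyl-3-(iodomethyl)-7-methoxy-2,3-dihydro-1-benzofuran-2-yl]-2-methoxyphenoxy}dimethylsilane F6. Williamson etherification with 6 (K2CO3, acetone, reflux) then gives 11.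

Further compounds
F1 | step 3 | ethyl (E)-3-(4-{[tert-butyl(dimethyl)silyl]oxy}-3-methoxyphenyl)prop-2-enoate | CCOC(=O)/C=C/c1ccc(O[Si](C)(C)C(C)(C)C)c(OC)c1
F2 | step 3 | (E)-3-(4-{[tert-butyl(dimethyl)silyl]oxy}-3-methoxyphenyl)prop-2-en-1-ol | OC/C=C/c1ccc(O[Si](C)(C)C(C)(C)C)c(OC)c1
F3 | step 3 | {4-[(E)-3-(4-allyl-2-methoxyphenoxy)prop-1-enyl]-2-methoxyphenoxy}(tert-butyl)dimethylsilane | C=CCc1ccc(OC/C=C/c2ccc(O[Si](C)(C)C(C)(C)C)c(OC)c2)c(OC)c1
F4 | step 3 | racemic trans form of 11 (both enantiomers) | C=CCc1ccc(OC[C@H]2c3cc(CC=C)cc(OC)c3O[C@@H]2c4ccc(O[Si](C)(C)C(C)(C)C)c(OC)c4)c(OC)c1.C=CCc1ccc(OC[C@@H]2c3cc(CC=C)cc(OC)c3O[C@H]2c4ccc(O[Si](C)(C)C(C)(C)C)c(OC)c4)c(OC)c1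
F5 | step 5 | ethyl (2S,3S)-5-allyl-2-(4-{[tert-butyl(dimethyl)silyl]oxy}-3-methoxyphenyl)-7-methoxy-2,3-dihydro-1-benzofuran-3-carboxylate | CCOC(=O)[C@H]1c2cc(CC=C)cc(OC)c2O[C@@H]1c3ccc(O[Si](C)(C)C(C)(C)C)c(OC)c3
F6 | step 6 | tert-butyl{4-[(2S,3S)-5-allyl-3-(iodomethyl)-7-methoxy-2,3-dihydro-1-benzofuran-2-yl]-2-methoxyphenoxy}dimethylsilane | IC[C@H]1c2cc(CC=C)cc(OC)c2O[C@@H]1c3ccc(O[Si](C)(C)C(C)(C)C)c(OC)c3
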